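**Remark (one line):** the structure is taken exactly as drawn – a germacra-1(10)Z,4Z,11(13)-trien-12,6-olide whose 8-ester is (2S,3R)-2,3-dimethyloxirane-2-carboxylate (cis-methyl oxirane, i.e. the epoxide of a tiglate); germacrane numbering C1–C15 is used for all ten-membered-ring compounds, and compound numbers are those of the steps below.

## The problem

- The target 26 is a ten-membered carbocycle (C1–C10) with a trans-fused α-methylene-γ-butyrolactone across C6–C7.
- Both ring alkenes, C1=C10 and C4=C5, are trisubstituted and Z. Closing an open chain does not give this geometry reliably.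
- There are four contiguous stereocentres, C6 (R), C7 (S), C8 (S), C9 (R), and a remote one, C3 (S). O3 and O6 lie trans across the Z C4=C5 bond; O8 and O9 are erythro.
- C7 can control C6 (lactone fusion) and C8. C3 is too far from the others and must come from a small ring or a reagent.
- Three oxygens must be told apart: the 3-acetate, the 8-epoxy ester and the free 9-OH beside it.
- Fragile groups: the α-methylene lactone (Michael acceptor towards hydride, phosphines, bases), the α,β-epoxy ester, the 8-acyloxy/9-hydroxy pair (acyl migration under base), and the skipped 1,5-diene.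
- The enabling feature has two parts:
  - C9, the only ring carbon that can be a ketone, lies four bonds from C5. A bond C4–C9 would close atoms C9, C10, C1, C2, C3, C4 into a 2-methylcyclohex-2-enol that already holds C1=C10 as an endocyclic, hence Z, alkene.
  - The unit C4=C5–C6(O–C12) is the adduct of a carboxylic acid O–H across a C4=C5=C6 allene.
  - Together these make the ring the product of an oxy-Cope shift of a 1-alkenyl-2-ethynylcyclohexenol.

## Retrosynthesis

**26 ⇒ 25 ⇒ 24 ⇒ 23.** The last bonds made are C9–H (ketone reduction), then the C3–O acetate bond, then a silyl ether is removed. C9 stays a ketone to the end, so the 9-OH never competes in an acylation and never sits next to the 8-ester under base. The acetate is put on with inversion (Mitsunobu), because the ring fragment is most easily made with O3 cis to the C4 alkyne arm, which leads to 3R in 23. These cuts remove one stereocentre and two protecting-group problems; the forward steps must spare the methylene lactone.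

**23 ⇒ 22.** Cut the lactone C6–O bond and the C5–H bond: 22 is a ten-membered cyclic allene (C4=C5=C6) with an acrylic acid on C7. This replaces two stereo-elements of 23 (the C6 centre and the Z C4=C5 geometry) by an allene whose axis need not be controlled. The alternative cut at C6–C7 leaves both elements to a macrocyclisation. The forward reaction must add O–H across C5=C6 so that C3 and C6 end cis on the alkene and O6 ends trans to the C7 side chain.

**22 ⇒ 20 ⇒ 19 ⇒ 15 + 18.** Adjust the oxidation level at C12 (acid 22 from alcohol 20 via enal 21, silyl ether 19) and cut the C8–O acyl bond. The ester is formed with inversion from the 8R ketol 15, because that epimer is the one expected from peripheral attack on the ring enolate. Acid 18 comes from 16 via 17 by Sharpless epoxidation and oxidation.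

**15 ⇒ 12 (key).** Reconnect C4–C9, cut C6–C7 and remove O8: a retro anionic oxy-Cope shift plus enolate hydroxylation, through alkoxide 13 and enolate 14. The other six-membered-ring reconnection, C1–C6, would leave C1=C10 to be formed in the shift with uncertain geometry. The cut at C4–C9 keeps C1=C10 inside the six-membered ring, and the linear alkyne arm removes the geometry question at C4=C5 from this step. Precursor 12 is a cyclohexenol with three stereocentres, all set by additions to a six-membered ring. The forward step must transfer these to C7 and create the ten-membered ring and the C8 oxygen in one flask.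

**12 ⇒ 6 + 10.** Cut C8–C9: 1,2-addition of dienyllithium 11 (from iodide 10) to enone 6. The addition must come anti to the ethynyl group.

**6 ⇒ 5 ⇒ 4 ⇒ 3 ⇒ 2 ⇒ 1; 10 ⇒ 9 ⇒ 8 ⇒ 7.** The enone comes from 2-methylcyclohexane-1,3-dione 1 by C-ethynylation (2), desymmetrising reduction (3), silylation (4), methylation (5) and dehydrogenation. The iodide comes from diol 7 by monosilylation (8), oxidation (9) and Takai olefination.

## Roads not taken

**Alternative 1:** (the obvious one) cut C6–C7 and the lactone C–O bond; the forward key step is an intramolecular Barbier or Nozaki–Hiyama–Kishi allylation of the open-chain formyl 2-(bromomethyl)acrylate A1, closing the ring and the lactone together.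
- A1 needs both Z trisubstituted alkenes and three stereocentres (C3, C8, C9) built on an open chain.
- Its Z-enal is prone to isomerise.
- C6 and C7 are set in a macrocyclisation whose facial control on a Z,Z chain cannot be predicted.
- The chosen plan gets one Z alkene from a six-membered ring, the other from a ring constraint, and sets C7 by chirality transfer from a small ring.

**Alternative 2:** cut C4=C5; the forward key step is ring-closing metathesis of diene lactone A2 with a second-generation Grubbs catalyst.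
- A trisubstituted alkene in a strained ten-membered ring is the hardest case for metathesis.
- The Z/E outcome is not under control, and the α-methylene lactone is a competing alkene.
- A2 already carries all six stereocentres and both esters, so a failure comes late.

**Alternative 3:** cut C6–C7 with the oxygen kept on C6; the forward key step is a [2,3]-Wittig ring contraction of the thirteen-membered diallyl ether A3.
- Deprotonation must choose C6 over C13.
- Two stereocentres are set at once in a flexible ring.
- The open chain with both Z alkenes and a macro-etherification are still needed, so the route is longer than the ring expansion of a cyclohexenol.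

Key step: step 10

## Steps

Step 1
Reactants: 1 2-methylcyclohexane-1,3-dione
Product: 2 2-ethynyl-2-methylcyclohexane-1,3-dione
Conditions: TMS-EBX, Bu4NF, THF, −78 °C to rt
Reagents that add atoms: 1-[(trimethylsilyl)ethynyl]-1,2-benziodoxol-3(1H)-one (TMS-EBX), C[Si](C)(C)C#CI1OC(=O)c2ccccc12
Why: Electrophilic alkynylation of a stabilised enolate by an ethynyl benziodoxolone; fluoride unmasks the ethynyl iodane, the dione enolate attacks it at carbon, and the quaternary (prochiral) C4 with its two-carbon arm C5–C6 is formed.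

Step 2
Reactants: 2 2-ethynyl-2-methylcyclohexane-1,3-dione
Product: 3 (2R,3R)-2-ethynyl-3-hydroxy-2-methylcyclohexan-1-one (OH cis to ethynyl)
Conditions: (S)-2-methyl-CBS-oxazaborolidine (10 mol%), catecholborane, toluene, −78 °C
Reagents that add atoms: none
Why: Corey–Bakshi–Shibata reduction desymmetrises the dione: the catalyst fixes the carbinol as 3R (quaternary carbon as the large group), and the carbonyl reduced is the one that lets hydride enter anti to the slim, pseudo-axial ethynyl group, so OH ends cis to ethynyl and the quaternary centre becomes 2R. At low temperature the reduction should stop at the hydroxy ketone.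

Step 3
Reactants: 3 (2R,3R)-2-ethynyl-3-hydroxy-2-methylcyclohexan-1-one
Product: 4 (2R,3R)-2-ethynyl-2-methyl-3-[(triisopropylsilyl)oxy]cyclohexan-1-one
Conditions: iPr3SiOSO2CF3, 2,6-lutidine, CH2Cl2, −78 to 0 °C
Reagents that add atoms: triisopropylsilyl trifluoromethanesulfonate, CC(C)[Si](C(C)C)(C(C)C)OS(=O)(=O)C(F)(F)F
Why: Silylation of a hindered secondary alcohol by a silyl triflate; the bulky silyl group is chosen because it should neither migrate to the tertiary alkoxide of step 10 nor act as a nucleophile in step 16.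

Step 4
Reactants: 4 (2R,3R)-2-ethynyl-2-methyl-3-[(triisopropylsilyl)oxy]cyclohexan-1-one
Product: 5 (2R,3R)-2-ethynyl-2,6-dimethyl-3-[(triisopropylsilyl)oxy]cyclohexan-1-one (both C6 epimers)
Conditions: LiN(iPr)2, THF, −78 °C; MeI
Reagents that add atoms: iodomethane, CI
Why: Enolate alkylation; enolisation can only occur at C6 because C2 is quaternary, and both epimers converge in step 5. Any acetylide formed should hand its charge to the more stable enolate before methylation.

Step 5
Reactants: 5 (2R,3R)-2-ethynyl-2,6-dimethyl-3-[(triisopropylsilyl)oxy]cyclohexan-1-one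
Product: 6 (5R,6R)-6-ethynyl-2,6-dimethyl-5-[(triisopropylsilyl)oxy]cyclohex-2-en-1-one
Conditions: IBX, DMSO/toluene, 70 °C
Reagents that add atoms: none
Why: IBX dehydrogenation of a ketone via its enol gives the endocyclic, more substituted enone; this ring alkene becomes the Z C1=C10 bond of the target.

Step 6
Reactants: 7 2-methylidenepropane-1,3-diol
Product: 8 2-{[(triethylsilyl)oxy]methyl}prop-2-en-1-ol
Conditions: NaH (1.0 equiv), THF, 0 °C; Et3SiCl (1.0 equiv)
Reagents that add atoms: chlorotriethylsilane, CC[Si](CC)(CC)Cl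
Why: Monosilylation of a symmetrical diol through its poorly soluble monosodium alkoxide.

Step 7
Reactants: 8 2-{[(triethylsilyl)oxy]methyl}prop-2-en-1-ol
Product: 9 2-{[(triethylsilyl)oxy]methyl}prop-2-enal
Conditions: MnO2, CH2Cl2, rt
Reagents that add atoms: none
Why: Selective oxidation of an allylic alcohol to the enal on manganese dioxide; the silyl ether is untouched.

Step 8
Reactants: 9 2-{[(triethylsilyl)oxy]methyl}prop-2-enal
Product: 10 triethyl{[(3E)-4-iodo-2-methylidenebut-3-en-1-yl]oxy}silane
Conditions: CrCl2, CHI3, THF, 0 °C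
Reagents that add atoms: iodoform, C(I)(I)I
Why: Takai olefination converts the aldehyde into the E vinyl iodide; the E geometry later places the C7 side chain pseudo-equatorial in step 10.

Step 9
Reactants: 10 triethyl{[(3E)-4-iodo-2-methylidenebut-3-en-1-yl]oxy}silane; 6 (5R,6R)-6-ethynyl-2,6-dimethyl-5-[(triisopropylsilyl)oxy]cyclohex-2-en-1-one
Product: 12 (1S,5R,6R)-6-ethynyl-2,6-dimethyl-1-[(1E)-3-{[(triethylsilyl)oxy]methyl}buta-1,3-dien-1-yl]-5-[(triisopropylsilyl)oxy]cyclohex-2-en-1-ol, via alkenyllithium 11 (not isolated)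
Conditions: 10, t-BuLi (2 equiv per iodide), Et2O, −78 °C; then 6 (11 used at 2.2 equiv), −78 to −40 °C; aq NH4Cl
Reagents that add atoms: none
Why: Iodine–lithium exchange with retention of the E geometry, then 1,2-addition to the enone; one equivalent of 11 is consumed by the acetylenic proton. In the favoured half-chair of 6 the ethynyl group is pseudo-axial and the methyl and silyloxy groups equatorial, so axial attack anti to ethynyl should set the carbinol centre as 1S (dienyl trans to ethynyl).

Step 10
Reactants: 12 (1S,5R,6R)-6-ethynyl-2,6-dimethyl-1-[(1E)-3-{[(triethylsilyl)oxy]methyl}buta-1,3-dien-1-yl]-5-[(triisopropylsilyl)oxy]cyclohex-2-en-1-ol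
Product: 15 (3R,7R,8R)-8-hydroxy-12-[(triethylsilyl)oxy]-3-[(triisopropylsilyl)oxy]germacra-1(10)Z,4,5,11(13)-tetraen-9-one (4,5-allene of Sa configuration), via potassium alkoxide 13 (not isolated), via potassium enolate 14 (not isolated)
Conditions: KN(SiMe3)2 (1.05 equiv), 18-crown-6, THF, −78 to 45 °C; then −78 °C, 2-(phenylsulfonyl)-3-phenyloxaziridine; aq NH4Cl
Reagents that add atoms: 2-(benzenesulfonyl)-3-phenyloxaziridine, O=S(=O)(c1ccccc1)N1OC1c1ccccc1
Why: Alkoxide 13 undergoes the acetylenic variant of the anionic oxy-Cope rearrangement: C4–C9 breaks while C6–C7 forms through a six-centre array, so the cyclohexenol grows by four atoms into the ten-membered ring (ring expansion by a [3,3] shift, not an end-to-end closure) and the alkyne becomes the C4=C5=C6 allene. The closest known reactions are the anionic oxy-Cope ring expansion of 1,2-dialkenylcyclohexanols with hydroxylation of the enolate in the same flask, and the oxy-Cope shift of 1-en-5-yn-3-ols to allenyl carbonyl compounds. The shift can only start from the ring-flipped half-chair in which ethynyl and dienyl are both pseudo-equatorial (gauche); there C6 meets C7 on the face of the dienyl unit that keeps the C11 branch of the E alkene pseudo-equatorial. C4 and C9 are destroyed and their configuration passes to C7 (target geometry) and to the allene axis, which need not be controlled further. C1=C10 stays Z because it was the endocyclic alkene of the six-membered ring. In enolate 14, H7 is eclipsed with the C–O bond and the side chain points away, so the oxaziridine should enter C8 from the outer face of the ring, anti to the C7–C6 ring bond, giving the 8R ketol that the invertive esterification of step 13 needs. The step needs the [3,3] shift to beat retro-addition of the hindered alkoxide (favoured by irreversible enolate formation) and oxygen transfer to C8 only (C8 is the only nucleophilic carbon of the cross-conjugated enolate).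

Step 11
Reactants: 16 (2E)-2-methylbut-2-en-1-ol
Product: 17 [(2R,3R)-2,3-dimethyloxiran-2-yl]methanol
Conditions: Ti(OiPr)4 (cat.), D-(−)-diethyl tartrate (cat.), t-BuOOH, 4 Å sieves, CH2Cl2, −20 °C
Reagents that add atoms: tert-butyl hydroperoxide, CC(C)(C)OO
Why: Sharpless asymmetric epoxidation; the D-tartrate delivers oxygen to the face that gives the (2R,3R) epoxy alcohol, and the E alkene fixes the cis relation of the two methyl groups.

Step 12
Reactants: 17 [(2R,3R)-2,3-dimethyloxiran-2-yl]methanol
Product: 18 (2S,3R)-2,3-dimethyloxirane-2-carboxylic acid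
Conditions: RuCl3 hydrate (cat.), NaIO4, MeCN/EtOAc/H2O, 0 °C
Reagents that add atoms: water, O
Why: Ruthenium tetroxide oxidation of an epoxy alcohol to the glycidic acid, a transformation known to leave the epoxide intact; no stereocentre is touched (the descriptor at C2 changes only by priority).

Step 13
Reactants: 15 (3R,7R,8R)-8-hydroxy-12-[(triethylsilyl)oxy]-3-[(triisopropylsilyl)oxy]germacra-1(10)Z,4,5,11(13)-tetraen-9-one; 18 (2S,3R)-2,3-dimethyloxirane-2-carboxylic acid
Product: 19 (3R,7R,8S)-8-{[(2S,3R)-2,3-dimethyloxiran-2-yl]carbonyloxy}-12-[(triethylsilyl)oxy]-3-[(triisopropylsilyl)oxy]germacra-1(10)Z,4,5,11(13)-tetraen-9-one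
Conditions: PPh3, DIAD, toluene, 0 °C to rt
Reagents that add atoms: none
Why: Mitsunobu esterification; the carboxylate displaces the oxyphosphonium group at the carbonyl-activated C8 by SN2, so 8R becomes the 8S ester of the target. No other free hydroxyl is present.

Step 14
Reactants: 19 (3R,7R,8S)-8-{[(2S,3R)-2,3-dimethyloxiran-2-yl]carbonyloxy}-12-[(triethylsilyl)oxy]-3-[(triisopropylsilyl)oxy]germacra-1(10)Z,4,5,11(13)-tetraen-9-one
Product: 20 (3R,7R,8S)-8-{[(2S,3R)-2,3-dimethyloxiran-2-yl]carbonyloxy}-12-hydroxy-3-[(triisopropylsilyl)oxy]germacra-1(10)Z,4,5,11(13)-tetraen-9-one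
Conditions: PPTS (cat.), MeOH, 0 °C
Reagents that add atoms: none
Why: Mild acid methanolysis removes the primary allylic triethylsilyl ether and leaves the hindered secondary triisopropylsilyl ether, the allene and the epoxy ester.

Step 15
Reactants: 20 (3R,7R,8S)-8-{[(2S,3R)-2,3-dimethyloxiran-2-yl]carbonyloxy}-12-hydroxy-3-[(triisopropylsilyl)oxy]germacra-1(10)Z,4,5,11(13)-tetraen-9-one
Product: 22 (3R,7R,8S)-8-{[(2S,3R)-2,3-dimethyloxiran-2-yl]carbonyloxy}-9-oxo-3-[(triisopropylsilyl)oxy]germacra-1(10)Z,4,5,11(13)-tetraen-12-oic acid, via enal 21 (not isolated)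
Conditions: MnO2, CH2Cl2, rt; filter; then NaClO2, NaH2PO4, 2-methylbut-2-ene, t-BuOH/H2O, 0 °C
Reagents that add atoms: sodium chlorite, [Na+].[O-]Cl=O
Why: Allylic oxidation to the enal and Pinnick oxidation to the acrylic acid; the alkene scavenger traps hypochlorous acid so the allene and ring alkenes are spared.

Step 16
Reactants: 22 (3R,7R,8S)-8-{[(2S,3R)-2,3-dimethyloxiran-2-yl]carbonyloxy}-9-oxo-3-[(triisopropylsilyl)oxy]germacra-1(10)Z,4,5,11(13)-tetraen-12-oic acid
Product: 23 (3R,6R,7S,8S)-8-{[(2S,3R)-2,3-dimethyloxiran-2-yl]carbonyloxy}-9-oxo-3-[(triisopropylsilyl)oxy]germacra-1(10)Z,4Z,11(13)-trien-12,6-olide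
Conditions: Ph3PAuCl (5 mol%), AgOSO2CF3 (5 mol%), CH2Cl2, 0 °C to rt
Reagents that add atoms: none
Why: Gold-catalysed cycloisomerisation of a 4,5-allenoic acid: the carboxyl oxygen closes the five-membered lactone at C6 (5-exo on C5=C6) and the C5–Au bond is protonated. In the planar gold–allyl cation the ring forces C3 and C7 to the inside of a U, which gives Z C4=C5; allylic strain keeps H7 in the plane, so the carboxyl adds on the face of its own side chain, trans to C8, giving 6R and the trans lactone.

Step 17
Reactants: 23 (3R,6R,7S,8S)-8-{[(2S,3R)-2,3-dimethyloxiran-2-yl]carbonyloxy}-9-oxo-3-[(triisopropylsilyl)oxy]germacra-1(10)Z,4Z,11(13)-trien-12,6-olide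
Product: 24 (3R,6R,7S,8S)-8-{[(2S,3R)-2,3-dimethyloxiran-2-yl]carbonyloxy}-3-hydroxy-9-oxogermacra-1(10)Z,4Z,11(13)-trien-12,6-olide
Conditions: HF·pyridine, pyridine, THF, 0 °C to rt
Reagents that add atoms: none
Why: Buffered fluoride desilylation, non-basic so that the methylene lactone and the α-acyloxy ketone are not attacked.

Step 18
Reactants: 24 (3R,6R,7S,8S)-8-{[(2S,3R)-2,3-dimethyloxiran-2-yl]carbonyloxy}-3-hydroxy-9-oxogermacra-1(10)Z,4Z,11(13)-trien-12,6-olide
Product: 25 (3S,6R,7S,8S)-3-acetoxy-8-{[(2S,3R)-2,3-dimethyloxiran-2-yl]carbonyloxy}-9-oxogermacra-1(10)Z,4Z,11(13)-trien-12,6-olide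
Conditions: AcOH, PPh3, DIAD, toluene, 0 °C
Reagents that add atoms: acetic acid, CC(=O)O
Why: Mitsunobu reaction with acetic acid installs the acetate and inverts C3 from 3R to 3S in one operation; C3 is the only free hydroxyl, and SN2 at C3 should be preferred over SN2′ at the hindered C5.

Step 19
Reactants: 25 (3S,6R,7S,8S)-3-acetoxy-8-{[(2S,3R)-2,3-dimethyloxiran-2-yl]carbonyloxy}-9-oxogermacra-1(10)Z,4Z,11(13)-trien-12,6-olide
Product: 26 (3S,6R,7S,8S,9R)-3-acetoxy-8-{[(2S,3R)-2,3-dimethyloxiran-2-yl]carbonyloxy}-9-hydroxygermacra-1(10)Z,4Z,11(13)-trien-12,6-olide (CNP0299903.2)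
Conditions: Zn(BH4)2, Et2O, −40 °C; aq NH4Cl
Reagents that add atoms: none
Why: Chelation-controlled 1,2-reduction of the α-acyloxy enone: zinc bridges the ketone and ester oxygens and hydride enters anti to C7, which should give the erythro 8,9 pair (9R). Zinc borohydride is expected not to reduce the lactone, the esters or the conjugated methylene group.

## Compound list

1 | 2-methylcyclohexane-1,3-dione | CC1C(=O)CCCC1=O | starting material
2 | 2-ethynyl-2-methylcyclohexane-1,3-dione | C#CC1(C)C(=O)CCCC1=O | intermediate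
3 | (2R,3R)-2-ethynyl-3-hydroxy-2-methylcyclohexan-1-one | C#C[C@@]1(C)C(=O)CCC[C@H]1O | intermediate
4 | (2R,3R)-2-ethynyl-2-methyl-3-[(triisopropylsilyl)oxy]cyclohexan-1-one | C#C[C@@]1(C)C(=O)CCC[C@H]1O[Si](C(C)C)(C(C)C)C(C)C | intermediate
5 | (2R,3R)-2-ethynyl-2,6-dimethyl-3-[(triisopropylsilyl)oxy]cyclohexan-1-one (C6 epimers) | C#C[C@@]1(C)C(=O)C(C)CC[C@H]1O[Si](C(C)C)(C(C)C)C(C)C | intermediate
6 | (5R,6R)-6-ethynyl-2,6-dimethyl-5-[(triisopropylsilyl)oxy]cyclohex-2-en-1-one | C#C[C@@]1(C)C(=O)C(C)=CC[C@H]1O[Si](C(C)C)(C(C)C)C(C)C | intermediate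
7 | 2-methylidenepropane-1,3-diol | C=C(CO)CO | starting material
8 | 2-{[(triethylsilyl)oxy]methyl}prop-2-en-1-ol | C=C(CO)CO[Si](CC)(CC)CC | intermediate
9 | 2-{[(triethylsilyl)oxy]methyl}prop-2-enal | C=C(C=O)CO[Si](CC)(CC)CC | intermediate
10 | triethyl{[(3E)-4-iodo-2-methylidenebut-3-en-1-yl]oxy}silane | I/C=C/C(=C)CO[Si](CC)(CC)CC | intermediate
11 | (1E)-3-{[(triethylsilyl)oxy]methyl}buta-1,3-dien-1-yllithium | [Li]/C=C/C(=C)CO[Si](CC)(CC)CC | intermediate
12 | (1S,5R,6R)-6-ethynyl-2,6-dimethyl-1-[(1E)-3-{[(triethylsilyl)oxy]methyl}buta-1,3-dien-1-yl]-5-[(triisopropylsilyl)oxy]cyclohex-2-en-1-ol | C#C[C@@]1(C)[C@](O)(/C=C/C(=C)CO[Si](CC)(CC)CC)C(C)=CC[C@H]1O[Si](C(C)C)(C(C)C)C(C)C | intermediate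
13 | potassium alkoxide of 12 | C#C[C@@]1(C)[C@]([O-])(/C=C/C(=C)CO[Si](CC)(CC)CC)C(C)=CC[C@H]1O[Si](C(C)C)(C(C)C)C(C)C.[K+] | intermediate
14 | potassium enolate of the ring-expanded allenyl ketone (C8=C9 enolate, O cis to C7) | [K+].[O-]/C1=C\[C@@H](C(=C)CO[Si](CC)(CC)CC)C=[C@@]=C(C)[C@H](O[Si](C(C)C)(C(C)C)C(C)C)C/C=C1/C | intermediate
15 | (3R,7R,8R)-8-hydroxy-12-[(triethylsilyl)oxy]-3-[(triisopropylsilyl)oxy]germacra-1(10)Z,4,5,11(13)-tetraen-9-one (Sa allene) | O=C1[C@H](O)[C@@H](C(=C)CO[Si](CC)(CC)CC)C=[C@@]=C(C)[C@H](O[Si](C(C)C)(C(C)C)C(C)C)C/C=C1/C | intermediate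
16 | (2E)-2-methylbut-2-en-1-ol | C/C=C(\C)CO | starting material
17 | [(2R,3R)-2,3-dimethyloxiran-2-yl]methanol | OC[C@@]1(C)O[C@@H]1C | intermediate
18 | (2S,3R)-2,3-dimethyloxirane-2-carboxylic acid | OC(=O)[C@@]1(C)O[C@@H]1C | intermediate
19 | (3R,7R,8S)-8-{[(2S,3R)-2,3-dimethyloxiran-2-yl]carbonyloxy}-12-[(triethylsilyl)oxy]-3-[(triisopropylsilyl)oxy]germacra-1(10)Z,4,5,11(13)-tetraen-9-one | O=C1[C@@H](OC(=O)[C@@]2(C)O[C@@H]2C)[C@@H](C(=C)CO[Si](CC)(CC)CC)C=[C@@]=C(C)[C@H](O[Si](C(C)C)(C(C)C)C(C)C)C/C=C1/C | intermediate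
20 | (3R,7R,8S)-8-{[(2S,3R)-2,3-dimethyloxiran-2-yl]carbonyloxy}-12-hydroxy-3-[(triisopropylsilyl)oxy]germacra-1(10)Z,4,5,11(13)-tetraen-9-one | O=C1[C@@H](OC(=O)[C@@]2(C)O[C@@H]2C)[C@@H](C(=C)CO)C=[C@@]=C(C)[C@H](O[Si](C(C)C)(C(C)C)C(C)C)C/C=C1/C | intermediate
21 | (3R,7R,8S)-8-{[(2S,3R)-2,3-dimethyloxiran-2-yl]carbonyloxy}-9-oxo-3-[(triisopropylsilyl)oxy]germacra-1(10)Z,4,5,11(13)-tetraen-12-al | O=C1[C@@H](OC(=O)[C@@]2(C)O[C@@H]2C)[C@@H](C(=C)C=O)C=[C@@]=C(C)[C@H](O[Si](C(C)C)(C(C)C)C(C)C)C/C=C1/C | intermediate
22 | (3R,7R,8S)-8-{[(2S,3R)-2,3-dimethyloxiran-2-yl]carbonyloxy}-9-oxo-3-[(triisopropylsilyl)oxy]germacra-1(10)Z,4,5,11(13)-tetraen-12-oic acid | O=C1[C@@H](OC(=O)[C@@]2(C)O[C@@H]2C)[C@@H](C(=C)C(=O)O)C=[C@@]=C(C)[C@H](O[Si](C(C)C)(C(C)C)C(C)C)C/C=C1/C | intermediate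
23 | (3R,6R,7S,8S)-8-{[(2S,3R)-2,3-dimethyloxiran-2-yl]carbonyloxy}-9-oxo-3-[(triisopropylsilyl)oxy]germacra-1(10)Z,4Z,11(13)-trien-12,6-olide | C=C1C(=O)O[C@@H]2/C=C(/C)[C@H](O[Si](C(C)C)(C(C)C)C(C)C)C/C=C(/C)C(=O)[C@@H](OC(=O)[C@@]3(C)O[C@@H]3C)[C@@H]12 | intermediate
24 | (3R,6R,7S,8S)-8-{[(2S,3R)-2,3-dimethyloxiran-2-yl]carbonyloxy}-3-hydroxy-9-oxogermacra-1(10)Z,4Z,11(13)-trien-12,6-olide | C=C1C(=O)O[C@@H]2/C=C(/C)[C@H](O)C/C=C(/C)C(=O)[C@@H](OC(=O)[C@@]3(C)O[C@@H]3C)[C@@H]12 | intermediate
25 | (3S,6R,7S,8S)-3-acetoxy-8-{[(2S,3R)-2,3-dimethyloxiran-2-yl]carbonyloxy}-9-oxogermacra-1(10)Z,4Z,11(13)-trien-12,6-olide | C=C1C(=O)O[C@@H]2/C=C(/C)[C@@H](OC(C)=O)C/C=C(/C)C(=O)[C@@H](OC(=O)[C@@]3(C)O[C@@H]3C)[C@@H]12 | intermediate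
26 | (3S,6R,7S,8S,9R)-3-acetoxy-8-{[(2S,3R)-2,3-dimethyloxiran-2-yl]carbonyloxy}-9-hydroxygermacra-1(10)Z,4Z,11(13)-trien-12,6-olide (CNP0299903.2) | C=C1C(=O)O[C@@H]2/C=C(/C)[C@@H](OC(C)=O)C/C=C(/C)[C@@H](O)[C@@H](OC(=O)[C@@]3(C)O[C@@H]3C)[C@@H]12 | target

## Step count and least certain steps

Total step count: 19. Longest linear sequence: 14 (steps 1–5, 9, 10, 13–19).

**Step 10 (key step).** The reactive half-chair carries three pseudo-axial groups, so the [3,3] shift may be slow enough for retro-addition of the dienyl anion, or proton transfer to the acetylide, to take over.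
- Fallback, from 12 back to 15: a neutral, two-stage version. Silylate 12 (Me3SiCl, imidazole) to the trimethylsilyl ether F1. Rearrange it thermally (o-dichlorobenzene, 180 °C) to the ring-expanded trimethylsilyl enol ether F2. Carry out a Rubottom oxidation with dimethyldioxirane at −78 °C and a mild acidic work-up, which returns 15.

**Step 16.** The carboxyl group may add to the wrong face or the wrong terminus of the gold-bound allene (6-epimer, E alkene or seven-membered lactone), or the allene may be consumed by protonation and elimination.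
- Fallback, from 22 back to 23: iodolactonisation (I2, NaHCO3, MeCN), a strictly anti addition with the large iodine on the outside of the ring, gives the 5-iodo lactone F3. Reductive removal of iodine with retention of the alkene geometry (Bu3SnH, Pd(PPh3)4) gives 23.

**Step 13.** The oxyphosphonium derivative of the α-ketol may enolise or eliminate, or the hindered acid may react through an acyloxyphosphonium path with retention.
- Fallback, from 15 back to 19: convert 15 into the α-keto triflate F4 (triflic anhydride, 2,6-lutidine, −78 °C) and displace it with 18 and Cs2CO3 (18-crown-6, toluene), again with inversion. If step 10 should give the 8S ketol instead, the same ester is reached with retention by carbodiimide coupling.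

**Step 19.** Hydride may be delivered to the wrong face of the C9 ketone (threo 8,9 pair) if chelation by the acyloxy group is weak, or may add in a conjugate sense to the methylene lactone.
- Fallback, from 25 back to 26: hand the facial choice to a catalyst – Corey–Bakshi–Shibata reduction of the enone with catecholborane at −78 °C, choosing the oxazaborolidine enantiomer that delivers 9R. No new compound is involved.

**Step 9.** Facial selectivity of the addition may be poor if the bulky dienyllithium does not follow the axial trajectory anti to the ethynyl group; only the 1S epimer leads to the right C7.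
- Fallback, from 9 and 6 back to 12: convert 9 into the enyne triethyl[(2-methylidenebut-3-yn-1-yl)oxy]silane F5 (dimethyl (1-diazo-2-oxopropyl)phosphonate, K2CO3, MeOH). Add its lithium acetylide, a small linear nucleophile with a strong preference for axial attack, to 6 to give the propargylic alcohol F6. Reduce F6 to the E dienyl carbinol 12 with NaAlH2(OCH2CH2OMe)2 (trans-hydroalumination of the propargylic alcohol).

## Further compounds

F1 | step 10 | trimethylsilyl ether of 12 | C#C[C@@]1(C)[C@](O[Si](C)(C)C)(/C=C/C(=C)CO[Si](CC)(CC)CC)C(C)=CC[C@H]1O[Si](C(C)C)(C(C)C)C(C)C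
F2 | step 10 | ring-expanded trimethylsilyl enol ether (9-trimethylsilyloxy-germacra-1(10)Z,4,5,8,11(13)-pentaene) | C[Si](C)(C)O/C1=C\[C@@H](C(=C)CO[Si](CC)(CC)CC)C=[C@@]=C(C)[C@H](O[Si](C(C)C)(C(C)C)C(C)C)C/C=C1/C
F3 | step 16 | 5-iodo derivative of lactone 23 | C=C1C(=O)O[C@@H]2/C(I)=C(/C)[C@H](O[Si](C(C)C)(C(C)C)C(C)C)C/C=C(/C)C(=O)[C@@H](OC(=O)[C@@]3(C)O[C@@H]3C)[C@@H]12
F4 | step 13 | 8-O-trifluoromethanesulfonate of 15 | O=C1[C@H](OS(=O)(=O)C(F)(F)F)[C@@H](C(=C)CO[Si](CC)(CC)CC)C=[C@@]=C(C)[C@H](O[Si](C(C)C)(C(C)C)C(C)C)C/C=C1/C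
F5 | step 9 | triethyl[(2-methylidenebut-3-yn-1-yl)oxy]silane | C#CC(=C)CO[Si](CC)(CC)CC
F6 | step 9 | (1R,5R,6R)-6-ethynyl-2,6-dimethyl-1-(3-{[(triethylsilyl)oxy]methyl}but-3-en-1-yn-1-yl)-5-[(triisopropylsilyl)oxy]cyclohex-2-en-1-ol | C#C[C@@]1(C)[C@](O)(C#CC(=C)CO[Si](CC)(CC)CC)C(C)=CC[C@H]1O[Si](C(C)C)(C(C)C)C(C)C
F0 | step 19 | none | none
A1 | alternative 1 | open-chain Z,Z formyl 2-(bromomethyl)acrylate (tris-TBS ether) for the Barbier closure of C6–C7 | O=C/C=C(/C)[C@@H](O[Si](C)(C)C(C)(C)C)C/C=C(/C)[C@@H](O[Si](C)(C)C(C)(C)C)[C@@H](O[Si](C)(C)C(C)(C)C)/C=C(\CBr)C(=O)OC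
A2 | alternative 2 | seco-4,5 diene lactone for ring-closing metathesis | C=C1C(=O)O[C@H](C=C)[C@H]1[C@H](OC(=O)[C@@]2(C)O[C@@H]2C)[C@H](O)/C(C)=C\C[C@H](OC(C)=O)C(C)=C
A3 | alternative 3 | thirteen-membered diallyl ether for the [2,3]-Wittig ring contraction | O1C/C(CO[Si](C)(C)C(C)(C)C)=C\[C@H](O[Si](C)(C)C(C)(C)C)[C@H](O[Si](C)(C)C(C)(C)C)/C(C)=C\C[C@H](O[Si](C)(C)C(C)(C)C)/C(C)=C\C1
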